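**Strategy.** Both ester oxygens of the central benzene ring (O–C1 and O–C4, each flanked by the C2/C5 phenol oxygen and a C6/C3 4-hydroxyphenyl ring) are disconnected back to aryl ketones. A double Baeyer–Villiger oxidation of a 1,4-diacyl-2,5-bis(benzyloxy)-3,6-diarylbenzene inserts oxygen into both aryl–carbonyl bonds in one operation. The two different acyl groups are therefore placed by C–C bond formation, and no hydroxyl group ever has to be distinguished. The precursor is the penta-O-benzyl diketone, assembled from a symmetrical dibromide by two successive bromine–lithium exchanges and aldehyde additions. Global hydrogenolysis finishes the synthesis.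

Key step: step 7

Remark: where one transformation occurs at two or more equivalent sites in a single operation (steps 1, 2, 7, 8), the half-converted species are not numbered; the carbinol centres of 12–14 form without control and are erased in step 6.

**Step 1**
Reactants: 1 2,5-dibromo-1,4-benzoquinone; 2 4-(benzyloxy)aniline
Product: 4 2,5-bis[4-(benzyloxy)phenyl]-3,6-dibromo-1,4-benzoquinone, via 4-(benzyloxy)benzenediazonium chloride 3 (not isolated)
Conditions: 2 (2.6 equiv), NaNO2, aq HCl, 0 °C; then 1, NaOAc, acetone/H2O, 0 → 25 °C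
Reagents that add atoms: none
Why: Meerwein arylation, in which the aryl radical released from the diazonium salt adds to the only two C–H carbons of the quinone and the adduct radical is re-oxidised by further diazonium ion, so that only the 2,5-dibromo-3,6-diaryl isomer can form.

**Step 2**
Reactants: 4 2,5-bis[4-(benzyloxy)phenyl]-3,6-dibromo-1,4-benzoquinone
Product: 6 1,4-bis(benzyloxy)-2,5-bis[4-(benzyloxy)phenyl]-3,6-dibromobenzene, via dibromodiarylhydroquinone 5 (not isolated)
Conditions: Na2S2O4, DMF/H2O, rt; then K2CO3, BnBr, 60 °C, under Ar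
Reagents that add atoms: benzyl bromide, BrCc1ccccc1
Why: Dithionite reduction of the quinone followed by Williamson benzylation of the hydroquinone, with reduction carried out first so that the vinylogous acyl bromide is gone before carbonate is added.

**Step 3**
Reactants: 7 ethyl (S)-3-hydroxybutanoate
Product: 8 ethyl (S)-3-(benzyloxy)butanoate
Conditions: BnOC(=NH)CCl3, TfOH (cat.), CH2Cl2/cyclohexane, 0 °C → rt
Reagents that add atoms: benzyl 2,2,2-trichloroacetimidate, ClC(Cl)(Cl)C(=N)OCc1ccccc1
Why: Acid-catalysed O-benzylation with the trichloroacetimidate avoids the base that would cause retro-aldol cleavage or β-elimination of the β-hydroxy ester, and the C–O bond at the stereocentre is not broken, so (S) is retained.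

**Step 4**
Reactants: 8 ethyl (S)-3-(benzyloxy)butanoate
Product: 9 (S)-3-(benzyloxy)butanal
Conditions: DIBAL-H (1.05 equiv), CH2Cl2, −78 °C; Rochelle salt work-up
Reagents that add atoms: none
Why: Partial ester reduction with DIBAL-H stops at the aluminium hemiacetal at −78 °C (helped by chelation to the β-benzyloxy oxygen) and releases the aldehyde on work-up without touching the stereocentre.

**Step 5**
Reactants: 6 1,4-bis(benzyloxy)-2,5-bis[4-(benzyloxy)phenyl]-3,6-dibromobenzene; 10 3-phenylpropanal; 9 (S)-3-(benzyloxy)butanal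
Product: 14 (3S)-3-(benzyloxy)-1-{2,5-bis(benzyloxy)-3,6-bis[4-(benzyloxy)phenyl]-4-(1-hydroxy-3-phenylpropyl)phenyl}butan-1-ol (mixture of carbinol epimers), via bromo aryllithium 11 (not isolated), via lithium bromo alkoxide 12 (not isolated), via lithiated lithium alkoxide 13 (not isolated)
Conditions: n-BuLi (1.0 equiv), THF, −78 °C; 10 (1.0 equiv); n-BuLi (1.1 equiv), −78 °C; 9 (1.3 equiv); then H2O
Reagents that add atoms: none
Why: Bromine–lithium exchange with one equivalent of n-BuLi desymmetrises the dibromide because a second exchange on an aryllithium is disfavoured, 1,2-addition to 10 gives an alkoxide that is inert to the second exchange, and the second aryllithium adds to 9 without involving its (S)-centre.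

**Step 6**
Reactants: 14 the diol from step 5
Product: 15 (S)-3-(benzyloxy)-1-{2,5-bis(benzyloxy)-3,6-bis[4-(benzyloxy)phenyl]-4-(3-phenylpropanoyl)phenyl}butan-1-one
Conditions: Dess–Martin periodinane, CH2Cl2, 0 °C → rt
Reagents that add atoms: none
Why: Dess–Martin oxidation converts both hindered secondary benzylic alcohols to ketones under non-basic conditions, so the β-benzyloxy ketone cannot lose benzyl alcohol by E1cB elimination and the (S)-centre stays intact.

**Step 7**
Reactants: 15 the penta-O-benzyl diketone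
Product: 16 2,5-bis(benzyloxy)-3,6-bis[4-(benzyloxy)phenyl]-4-[(3-phenylpropanoyl)oxy]phenyl (S)-3-(benzyloxy)butanoate
Conditions: m-CPBA (excess), TFA (cat.), CH2Cl2, 0 °C → rt, dark
Reagents that add atoms: m-CPBA, OOC(=O)c1cccc(Cl)c1
Why: Each ketone, twisted out of the ring plane by its benzyloxy and aryl neighbours and so about as electrophilic as an aliphatic ketone, should add the peracid to give a Criegee adduct, from which ring carbon C1 (or C4) migrates from the carbonyl carbon to the proximal peroxide oxygen as 3-chlorobenzoate leaves, forming both C(aryl)–O ester bonds in the same flask. The closest known reaction type is the Baeyer–Villiger oxidation of ortho-alkoxy and 2,6-disubstituted aryl alkyl ketones to aryl esters. No ring is closed and no stereocentre is formed; the (S)-centre lies β to the carbonyl, outside the migrating bonds, and no base is present that could eliminate benzyl alcohol. The step needs aryl-over-alkyl migration: both competing groups are primary CH2 carbons (one further deactivated by its β-oxygen), whereas the ring carbon carries an ortho benzyloxy donor and relieves steric strain on leaving the crowded carbonyl. It also needs the oxidant to spare the rings: all five hydroxyls are benzylated so no phenol can be oxidised to a quinone, and acid-catalysed m-CPBA is chosen over trifluoroperacetic acid to avoid hydroxylation of the alkoxy-substituted outer rings.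

**Step 8**
Reactants: 16 the penta-O-benzyl diester
Product: 17 2,5-dihydroxy-3,6-bis(4-hydroxyphenyl)-4-[(3-phenylpropanoyl)oxy]phenyl (S)-3-hydroxybutanoate (CNP0296884.1)
Conditions: H2 (1 atm), Pd(OH)2/C, EtOAc/THF, rt; filtration and concentration under Ar
Reagents that add atoms: none
Why: Catalytic hydrogenolysis cleaves the four aryl benzyl ethers and the secondary alkyl benzyl ether under neutral, aprotic conditions, which leaves both aryl esters in place and offers no base for acyl migration to the neighbouring phenols.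

**Compound list**
1 | 2,5-dibromo-1,4-benzoquinone | O=C1C=C(Br)C(=O)C=C1Br | starting material
2 | 4-(benzyloxy)aniline | Nc1ccc(OCc2ccccc2)cc1 | starting material
3 | 4-(benzyloxy)benzenediazonium chloride | N#[N+]c1ccc(OCc2ccccc2)cc1.[Cl-] | intermediate
4 | 2,5-bis[4-(benzyloxy)phenyl]-3,6-dibromo-1,4-benzoquinone | O=C1C(Br)=C(c2ccc(OCc3ccccc3)cc2)C(=O)C(Br)=C1c1ccc(OCc2ccccc2)cc1 | intermediate
5 | 2,5-bis[4-(benzyloxy)phenyl]-3,6-dibromobenzene-1,4-diol | Oc1c(Br)c(-c2ccc(OCc3ccccc3)cc2)c(O)c(Br)c1-c1ccc(OCc2ccccc2)cc1 | intermediate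
6 | 1,4-bis(benzyloxy)-2,5-bis[4-(benzyloxy)phenyl]-3,6-dibromobenzene | Brc1c(OCc2ccccc2)c(-c2ccc(OCc3ccccc3)cc2)c(Br)c(OCc2ccccc2)c1-c1ccc(OCc2ccccc2)cc1 | intermediate
7 | ethyl (S)-3-hydroxybutanoate | C[C@H](O)CC(=O)OCC | starting material
8 | ethyl (S)-3-(benzyloxy)butanoate | C[C@H](OCc1ccccc1)CC(=O)OCC | intermediate
9 | (S)-3-(benzyloxy)butanal | C[C@H](OCc1ccccc1)CC=O | intermediate
10 | 3-phenylpropanal | O=CCCc1ccccc1 | starting material
11 | {2,5-bis(benzyloxy)-3,6-bis[4-(benzyloxy)phenyl]-4-bromophenyl}lithium | [Li]c1c(OCc2ccccc2)c(-c2ccc(OCc3ccccc3)cc2)c(Br)c(OCc2ccccc2)c1-c1ccc(OCc2ccccc2)cc1 | intermediate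
12 | lithium 1-{2,5-bis(benzyloxy)-3,6-bis[4-(benzyloxy)phenyl]-4-bromophenyl}-3-phenylpropan-1-olate (racemic at the carbinol carbon) | [Li]OC(CCc1ccccc1)c1c(OCc2ccccc2)c(-c2ccc(OCc3ccccc3)cc2)c(Br)c(OCc2ccccc2)c1-c1ccc(OCc2ccccc2)cc1 | intermediate
13 | lithium 1-{2,5-bis(benzyloxy)-3,6-bis[4-(benzyloxy)phenyl]-4-lithiophenyl}-3-phenylpropan-1-olate | [Li]OC(CCc1ccccc1)c1c(OCc2ccccc2)c(-c2ccc(OCc3ccccc3)cc2)c([Li])c(OCc2ccccc2)c1-c1ccc(OCc2ccccc2)cc1 | intermediate
14 | (3S)-3-(benzyloxy)-1-{2,5-bis(benzyloxy)-3,6-bis[4-(benzyloxy)phenyl]-4-(1-hydroxy-3-phenylpropyl)phenyl}butan-1-ol (both carbinol carbons unassigned) | C[C@H](OCc1ccccc1)CC(O)c1c(OCc2ccccc2)c(-c2ccc(OCc3ccccc3)cc2)c(C(O)CCc2ccccc2)c(OCc2ccccc2)c1-c1ccc(OCc2ccccc2)cc1 | intermediate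
15 | (S)-3-(benzyloxy)-1-{2,5-bis(benzyloxy)-3,6-bis[4-(benzyloxy)phenyl]-4-(3-phenylpropanoyl)phenyl}butan-1-one | C[C@H](OCc1ccccc1)CC(=O)c1c(OCc2ccccc2)c(-c2ccc(OCc3ccccc3)cc2)c(C(=O)CCc2ccccc2)c(OCc2ccccc2)c1-c1ccc(OCc2ccccc2)cc1 | intermediate
16 | 2,5-bis(benzyloxy)-3,6-bis[4-(benzyloxy)phenyl]-4-[(3-phenylpropanoyl)oxy]phenyl (S)-3-(benzyloxy)butanoate | C[C@H](OCc1ccccc1)CC(=O)Oc1c(OCc2ccccc2)c(-c2ccc(OCc3ccccc3)cc2)c(OC(=O)CCc2ccccc2)c(OCc2ccccc2)c1-c1ccc(OCc2ccccc2)cc1 | intermediate
17 | 2,5-dihydroxy-3,6-bis(4-hydroxyphenyl)-4-[(3-phenylpropanoyl)oxy]phenyl (S)-3-hydroxybutanoate | C[C@H](O)CC(=O)Oc1c(O)c(-c2ccc(O)cc2)c(OC(=O)CCc2ccccc2)c(O)c1-c1ccc(O)cc1 | target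

**Totals.** Total step count: 8. Longest linear sequence: 6 steps (1, 2, 5, 6, 7, 8, or equally 3, 4, 5, 6, 7, 8).

**Steps most likely to fail**

Step 7. The peracid may fail to add to the two shielded carbonyl groups, a CH2 group may migrate in place of the ring carbon, or the alkoxy-substituted outer rings may be over-oxidised. The fallback gives up oxygen insertion and makes the C(aryl)–O bonds by boronate oxidation; it sets out from dibromide 6 and ester 8 and returns to the route at 16. Two bromine–lithium exchanges on 6 (n-BuLi, THF, −78 °C), trapping with trimethyl borate and oxidation with H2O2 should give 2,5-bis(benzyloxy)-3,6-bis[4-(benzyloxy)phenyl]benzene-1,4-diol F1, handled under argon. Acylation with one equivalent of 3-phenylpropanoyl chloride (pyridine, CH2Cl2, 0 °C) should give the mono(3-phenylpropanoate) F2 as the separable middle component of a statistical mixture, with recovered F1 recycled. Saponification of 8 (LiOH, THF/H2O, rt) should give (S)-3-(benzyloxy)butanoic acid F3, and Steglich esterification of F2 with F3 (DCC, DMAP cat., CH2Cl2) should give 16.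

Step 5. The aryllithium, crowded by a benzyloxy group and an aryl ring, may deprotonate the enolisable aldehydes instead of adding to them, or be quenched to the reduced arene before the second exchange. The fallback changes the order of bond formation: the carbonyl additions are done on a smaller, less basic aryllithium and the aryl rings are attached last by cross-coupling. It sets out from quinone 1 (with aldehydes 10 and 9) and returns at diol 14. Dithionite reduction of 1 should give 2,5-dibromobenzene-1,4-diol F4, and chlorination of its two free ring positions with sulfuryl chloride (Et2O/AcOH) should give 2,5-dibromo-3,6-dichlorobenzene-1,4-diol F5. Benzylation (BnBr, K2CO3, DMF) should give 1,4-bis(benzyloxy)-2,5-dibromo-3,6-dichlorobenzene F6. Two exchange/addition cycles as in step 5 (only bromine exchanges at −78 °C; first 10, then 9) should give (3S)-3-(benzyloxy)-1-[2,5-bis(benzyloxy)-3,6-dichloro-4-(1-hydroxy-3-phenylpropyl)phenyl]butan-1-ol F7. A double Suzuki–Miyaura coupling of F7 with 4-(benzyloxy)phenylboronic acid (Pd(OAc)2/SPhos, K3PO4, toluene/H2O, 100 °C) should then give 14.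

Step 1. The aryl radical may attack the bromine-bearing carbons with loss of bromine, or the second arylation may stall while the diazonium salt decomposes to tar. The fallback attaches the aryl rings by palladium-catalysed coupling instead of radical addition; it sets out from quinone 1 and returns at dibromide 6. Reductive benzylation of 1 under the conditions of step 2 should give 1,4-bis(benzyloxy)-2,5-dibromobenzene F8. Deprotonation with LDA (THF, −78 °C) at the ring C–H flanked by bromine and benzyloxy, followed by an iodine quench, should give 1,4-bis(benzyloxy)-2,5-dibromo-3-iodobenzene F9, and a second cycle should give 1,4-bis(benzyloxy)-2,5-dibromo-3,6-diiodobenzene F10. Chemoselective Suzuki–Miyaura coupling at the two C–I bonds with 4-(benzyloxy)phenylboronic acid (Pd(PPh3)4, Na2CO3, toluene/EtOH/H2O, 60 °C) should give 6.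

**Further compounds**
F1 | step 7 | 2,5-bis(benzyloxy)-3,6-bis[4-(benzyloxy)phenyl]benzene-1,4-diol | Oc1c(OCc2ccccc2)c(-c2ccc(OCc3ccccc3)cc2)c(O)c(OCc2ccccc2)c1-c1ccc(OCc2ccccc2)cc1
F2 | step 7 | 2,5-bis(benzyloxy)-3,6-bis[4-(benzyloxy)phenyl]-4-hydroxyphenyl 3-phenylpropanoate | Oc1c(OCc2ccccc2)c(-c2ccc(OCc3ccccc3)cc2)c(OC(=O)CCc2ccccc2)c(OCc2ccccc2)c1-c1ccc(OCc2ccccc2)cc1
F3 | step 7 | (S)-3-(benzyloxy)butanoic acid | C[C@H](OCc1ccccc1)CC(=O)O
F4 | step 5 | 2,5-dibromobenzene-1,4-diol | Oc1cc(Br)c(O)cc1Br
F5 | step 5 | 2,5-dibromo-3,6-dichlorobenzene-1,4-diol | Oc1c(Cl)c(Br)c(O)c(Cl)c1Br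
F6 | step 5 | 1,4-bis(benzyloxy)-2,5-dibromo-3,6-dichlorobenzene | Clc1c(OCc2ccccc2)c(Br)c(Cl)c(OCc2ccccc2)c1Br
F7 | step 5 | (3S)-3-(benzyloxy)-1-[2,5-bis(benzyloxy)-3,6-dichloro-4-(1-hydroxy-3-phenylpropyl)phenyl]butan-1-ol | C[C@H](OCc1ccccc1)CC(O)c1c(OCc2ccccc2)c(Cl)c(C(O)CCc2ccccc2)c(OCc2ccccc2)c1Cl
F8 | step 1 | 1,4-bis(benzyloxy)-2,5-dibromobenzene | Brc1cc(OCc2ccccc2)c(Br)cc1OCc1ccccc1
F9 | step 1 | 1,4-bis(benzyloxy)-2,5-dibromo-3-iodobenzene | Brc1c(I)c(OCc2ccccc2)c(Br)cc1OCc1ccccc1
F10 | step 1 | 1,4-bis(benzyloxy)-2,5-dibromo-3,6-diiodobenzene | Brc1c(I)c(OCc2ccccc2)c(Br)c(I)c1OCc1ccccc1
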